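## Analysis of the target

Compound numbers are those of the steps below (1–26). Atoms carry labdane numbers: ring A is C1–C5 and C10, ring B is C5–C10, C17 is the methyl on C8, C18 and C19 are the methyls on C4, C20 is the methyl on C10, and C11–C16 form the side chain. The β face is the face of the C10 methyl.

The target 26 is a labdane, (13Z)-6β-acetoxylabda-8,13-diene-7α,15-diol. It is a trans-fused decalin with a gem-dimethyl group at C4, an angular methyl at C10 and a tetrasubstituted C8=C9 alkene in ring B. C8 carries a methyl group and C9 carries a five-carbon chain that ends in a (Z)-trisubstituted allylic alcohol (C13=C14, C15–OH).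

There are four stereocentres, all in or next to ring B. C5 (α-H) and the quaternary C10 (β-methyl) define the trans ring fusion. C6 (β-acetoxy) and C7 (α-hydroxy) are trans-diaxial. All four are S, and the Z geometry of C13=C14 is a fifth stereo-element.

The sensitive groups are the allylic C7 hydroxyl (ionisation or transposition under acid), the secondary acetate next to a free hydroxyl (cleavage under base; migration is geometrically blocked between trans-diaxial oxygens), and the Z allylic alcohol.

Three things make the synthesis hard. The quaternary C10 sits next to the quaternary C4. The absolute configuration has to be set in a skeleton with no heteroatom handle in ring A. The acetoxy group has to be on the more crowded oxygen (6β, syn-axial to the methyls on C4 and C10) while the more accessible 7α oxygen stays free.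

The strategy rests on ring B. The trans oxygens at C6 and C7 can come from a C6=C7 alkene, and C11 on C9 can be a formyl group. Ring B is then the cyclohexene of a Diels–Alder adduct (diene C5=C6–C7=C8, dienophile C9=C10), and the chain C1–C4 that links C10 to C5 is ring A. Both rings can therefore be closed at once from an acyclic trienal.

## Retrosynthetic reasoning

**26 from 25.** Only two O–Si bonds are cut, at O7 and O15. The acetoxy group is already on O6 at this stage, so the hindered 6β-hydroxyl never has to be acylated selectively beside the more accessible 7α-hydroxyl. The forward step has to free both alcohols without acid strong enough to ionise the allylic C7–O bond and without base strong enough to cleave the ester.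

**25 from 19 and 23.** The C12–C13 bond is cut. The Z alkene is then brought in as the iodoalkene 23, whose geometry is fixed when alkyne 20 is converted into 22. It is carried into 25 by a stereoretentive sp3–sp2 cross-coupling of the alkylborane 24. Cutting at C9–C11 would mean forming a bond to the tetrasubstituted C9 of the crowded bicycle, and making C13=C14 on the bicycle would leave its geometry to an olefination. The forward step has to hydroborate only the terminal alkene of 19 and couple under conditions that spare the acetate.

**19 from 18.** C11=C12 is cut back to the C11 formyl group by a one-carbon olefination. The formyl carbon is the activating group of the dienophile in the key step, so it is used twice.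

**18 from 17 and 16.** The C8=C9 alkene is taken back to C8–H and C9–H beside the formyl group. In the forward direction the aldehyde is dehydrogenated through its silyl enol ether 17. This erases the C8 and C9 stereocentres that the cycloaddition creates. The dehydrogenation is placed after the oxygenation of C6 and C7 on purpose. If C8=C9 were present first, C7 would be an allylic epoxide carbon and would take the nucleophile instead of C6. One silylation does two jobs: it protects O7 and turns the formyl group of 16 into the enol ether.

**16 from 15, and 15 from 14.** The C6–O and C7–O bonds are cut back to the C6=C7 alkene of 14. Forward, the alkene is epoxidised on the open α face, and the epoxide 15 is opened in the trans-diaxial sense by an acetoxy nucleophile at C6. This inverts C6 and leaves the epoxide oxygen on C7, so the acyl group arrives on the correct oxygen without any selective acylation. The 8β-methyl group of 14, which is erased later, shields C7 on the β face during this opening.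

**14 from 13 (key disconnection).** The bonds C5–C10 and C8–C9 are cut. Ring B is the new cyclohexene of an intramolecular [4+2] cycloaddition and ring A is the ring formed by the tether. Both hindered ring-fusion bonds form intramolecularly, and C10 and C5 are set together. Trienal 13 has no stereocentre, so the absolute configuration has to come from a chiral amine catalyst acting on the formyl group. The forward step has to give the endo, trans-fused adduct on one face of the enal.

**13 from 12, and 12 from 10.** The aldehyde comes from the allylic alcohol 12. The trisubstituted C9=C10 alkene of 12 is cut at C10–C20 and C9–C11 and traced to the terminal alkyne 10 through the alkenylalane 11. A syn carbometalation fixes the E geometry rigorously. This matters because the dienophile geometry is translated into the ring fusion.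

**10 from 9, and 9 from 7 and 8.** After removal of the alkyne silyl group, the C6–C7 single bond of the diene is cut. The iodoalkene 7 and the boronic acid 8 are both E, and the coupling keeps both geometries.

**7 from 6, 6 from 4, 4 from 1 and 2.** C6 is added to the aldehyde 6 as an iodomethylidene unit. Aldehyde 6 comes from nitrile 4 through the imine derivative 5. The C3–C4 bond is cut last: the quaternary C4 with both of its methyl groups is nitrile 1, used as its anion 3, and the chain C1–C3 with the masked alkyne is chloride 2.

**23 from 22, and 22 from 20.** The silyl ether 23 comes from alcohol 22. Compound 22 is formed from 20 through the cyclic alanate 21, which places the metal, and then iodine, cis to the hydroxymethyl group.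

## Alternatives that were turned down

**Alternative 1:** Ring A is disconnected at C1–C10 and C4–C5, and ring B comes from a quinone. In the forward key step, diene A2 (4-methylpenta-1,3-diene) adds across the methyl-bearing double bond of quinone A3 (2,6-dimethyl-1,4-benzoquinone) under a chiral cationic boron Lewis acid. The product is the cis-fused ene-dione A1, in which C10 is set and C5 is epimerised afterwards.
- For: the two partners are cheap, and catalytic asymmetric cycloadditions of quinones have good support. Ring B arrives with oxygen at C6 and C9. A C6 ketone could be reduced from the open α face to the 6β alcohol, which avoids the crowded substitution at C6 that the chosen route needs. On this point A1 is the stronger intermediate.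
- Against: the diene terminus C4 of A2 carries two methyl groups, one of them pointing inside, which disfavours the s-cis conformer. The C4–C5 bond has to form intermolecularly at that fully substituted terminus. A1 then carries a superfluous C2=C3 alkene, two carbonyls that must be told apart, and a neopentyl C9 carbonyl that must accept the side chain, become part of C8=C9 and pass an oxygen on to C7.
- Comparison: the chosen route forms both ring-fusion bonds intramolecularly at unsubstituted CH termini of the diene, and C9 already carries the carbon needed for the side chain.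

**Alternative 2:** Ring B is disconnected at C9–C10. In the forward key step the acyl selenide A5 gives a C9 acyl radical (tin hydride chain), which adds 6-endo to C10 of the ring A enone. The resulting C5 radical is reduced to give the trans-fused dione A4.
- For: ring A comes from an inexpensive cyclohexenyl ketone. A nucleophilic acyl radical is polarity-matched with the enone β-carbon. A4 again carries a C6 ketone, which is better placed for the 6β oxygen than anything in the chosen route.
- Against: the only stereocentre of A5 is C8. It is α to the acyl group, it would have to relay its configuration to C10 across a planar radical centre, and it is destroyed later in any case. Addition to the fully substituted C10 is slow, so decarbonylation and premature reduction compete. After the cyclisation, two ketones have to be differentiated and the chain has to be attached to a hindered carbonyl.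
- Comparison: the chosen route sets C10 and C5 under catalyst control in a concerted step and needs no stoichiometric tin. Its weaker point is the oxygenation at C6.

**Alternative 3:** Ring B is disconnected at C7–C8 and C9–C10. In the forward key step the 2-silyloxydiene A8 of ring A adds to ynal A7 under a chiral boron Lewis acid to give the cyclohexadiene A6.
- For: this is the most convergent plan. A6 already contains the C8=C9 enal (no dehydrogenation is needed) and a masked C6 ketone. On step count and oxidation pattern it is stronger than the chosen route.
- Against: the diene terminus C10 of A8 is tetrasubstituted and lies in a ring next to the gem-dimethyl carbon. Dienes of this type are twisted out of conjugation, and the C9–C10 bond would have to form intermolecularly between that terminus and the substituted alkyne carbon. The only stereocentre, C10, would rest on an enantioselective ynal cycloaddition that has little support. C7 would then need hydroxylation beside an aldehyde and a ketone.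
- Comparison: the chosen route pays with extra steps after the cycloaddition, but it makes the quaternary centre intramolecularly with a catalyst class that is established for trienals.

Key step: step 8

## Remarks before the steps

- Chloride 2 and boronic acid 8 are taken as commercial. The (2S,5S) catalyst in step 8 is chosen from the usual shielding model of the imidazolidinone iminium ion.
- Short-lived species bound to palladium, chromium, phosphorus or the amine catalyst are discussed in the Why lines and carry no compound numbers.

## Route

Step 1
Reactants: 1 isobutyronitrile; 2 (5-chloropent-1-yn-1-yl)trimethylsilane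
Product: 4 2,2-dimethyl-7-(trimethylsilyl)hept-6-ynenitrile, via lithiated isobutyronitrile 3 (not isolated)
Conditions: LiN(i-Pr)2, THF, −78 °C; then 2, DMPU, −78 °C → rt
Reagents that add atoms: none
Why: The nitrile-stabilised tertiary carbanion alkylates the primary chloride by SN2 and builds the quaternary C4 with both methyl groups in one operation; the C-silyl group keeps the alkyne terminus from being deprotonated.

Step 2
Reactants: 4 2,2-dimethyl-7-(trimethylsilyl)hept-6-ynenitrile
Product: 6 2,2-dimethyl-7-(trimethylsilyl)hept-6-ynal, via N-aluminio aldimine 5 (not isolated)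
Conditions: i-Bu2AlH, CH2Cl2, −78 °C → 0 °C; then aqueous tartaric acid, rt
Reagents that add atoms: water, O
Why: i-Bu2AlH adds once to the hindered nitrile, and the N-aluminio imine survives until mild acidic hydrolysis releases the aldehyde, which has no α-hydrogen; the silylalkyne is not hydroaluminated at low temperature.

Step 3
Reactants: 6 2,2-dimethyl-7-(trimethylsilyl)hept-6-ynal
Product: 7 [(7E)-8-iodo-6,6-dimethyloct-7-en-1-yn-1-yl]trimethylsilane
Conditions: CrCl2, CHI3, THF/dioxane, 0 °C → rt
Reagents that add atoms: iodoform, IC(I)I
Why: Takai olefination: the gem-dichromium reagent made from iodoform and divalent chromium adds to the aldehyde and eliminates to the iodoalkene (C5=C6); the α-quaternary centre should reinforce the inherent E preference.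

Step 4
Reactants: 7 [(7E)-8-iodo-6,6-dimethyloct-7-en-1-yn-1-yl]trimethylsilane; 8 (E)-prop-1-en-1-ylboronic acid
Product: 9 trimethyl[(7E,9E)-6,6-dimethylundeca-7,9-dien-1-yn-1-yl]silane
Conditions: Pd(PPh3)4 (5 mol %), K3PO4, THF/H2O, 40 °C
Reagents that add atoms: none
Why: Suzuki–Miyaura coupling of an alkenyl iodide with an alkenylboronic acid (oxidative addition, transmetalation, reductive elimination at palladium) keeps the geometry of both partners, so the (E,E)-diene C5=C6–C7=C8 should form as one isomer.

Step 5
Reactants: 9 trimethyl[(7E,9E)-6,6-dimethylundeca-7,9-dien-1-yn-1-yl]silane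
Product: 10 (7E,9E)-6,6-dimethylundeca-7,9-dien-1-yne
Conditions: K2CO3 (0.2 equiv), MeOH, rt
Reagents that add atoms: none
Why: Carbonate-catalysed methanolysis of the C(sp)–Si bond frees the terminal alkyne; the diene is inert to these conditions.

Step 6
Reactants: 10 (7E,9E)-6,6-dimethylundeca-7,9-dien-1-yne
Product: 12 (2E,8E,10E)-3,7,7-trimethyldodeca-2,8,10-trien-1-ol, via alkenyldimethylalane 11 (not isolated)
Conditions: Me3Al, Cp2ZrCl2 (0.25 equiv), CH2Cl2, 0 °C → rt; then n-BuLi, THF, −78 °C; (CH2O)n, −78 °C → rt
Reagents that add atoms: trimethylaluminium, C[Al](C)C; formaldehyde (from paraformaldehyde), C=O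
Why: Zirconium-catalysed methylalumination (Negishi carboalumination) adds methyl and aluminium syn across the terminal alkyne with methyl on the internal carbon; the alkenylalane, activated as its aluminate, is hydroxymethylated with retention, so the trisubstituted C9=C10 alkene should be E.

Step 7
Reactants: 12 (2E,8E,10E)-3,7,7-trimethyldodeca-2,8,10-trien-1-ol
Product: 13 (2E,8E,10E)-3,7,7-trimethyldodeca-2,8,10-trienal
Conditions: MnO2 (excess), CH2Cl2, rt
Reagents that add atoms: none
Why: MnO2 oxidises the allylic alcohol selectively to the enal without isomerising the trisubstituted alkene or touching the diene.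

Step 8
Reactants: 13 (2E,8E,10E)-3,7,7-trimethyldodeca-2,8,10-trienal
Product: 14 (1S,2S,4aS,8aS)-2,5,5,8a-tetramethyl-1,2,4a,5,6,7,8,8a-octahydronaphthalene-1-carbaldehyde (trans-fused; 5α-H, 8β-methyl, 9β-formyl, 10β-methyl, C6=C7 alkene)
Conditions: (2S,5S)-5-benzyl-2-tert-butyl-3-methylimidazolidin-4-one·CF3SO3H (20 mol %), MeCN/H2O (98:2), 0 °C → rt
Reagents that add atoms: none
Why: The amine salt condenses with enal 13 to an α,β-unsaturated iminium ion whose lowered LUMO lets the C9=C10 dienophile add to the tethered C5=C6–C7=C8 diene in a concerted, asynchronous [4+2] cycloaddition, and hydrolysis of the adduct iminium ion returns the catalyst. The closest known reaction type is the imidazolidinone-catalysed intramolecular Diels–Alder reaction of β-monosubstituted (2E,8E,10E)-trienals to trans-fused decalin aldehydes; the β-methyl group of 13, which makes C10 quaternary, is the extension. Ring B closes as the new cyclohexene (bonds C5–C10 and C8–C9), and ring A closes as the tether ring, with the chain C1–C4 folded as a chair. C10 is set by the catalyst: the benzyl group covers one face of the iminium ion, so the diene should add to the open face of C9=C10, which for the (2S,5S) catalyst gives the 10β-methyl (10S) centre. C5 follows from the endo transition state, with the iminium carbon under the diene and the tether exo, which puts H5 anti to the C10 methyl (trans fusion). C9 follows from the E geometry of the enal (formyl cis to the C10 methyl), and C8 from the E geometry of C7=C8 (methyl cis to formyl). The step needs endo over exo selectivity and reaction through the E enal only; the gem-dimethyl group at C4 favours the folded conformer, and the strong-acid co-catalyst holds the aldehyde as iminium ion and disfavours the dienamine that would scramble the enal geometry.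

Step 9
Reactants: 14 (1S,2S,4aS,8aS)-2,5,5,8a-tetramethyl-1,2,4a,5,6,7,8,8a-octahydronaphthalene-1-carbaldehyde
Product: 15 trans-fused 3,4-epoxy-2,5,5,8a-tetramethyldecahydronaphthalene-1-carbaldehyde with the epoxide on the face opposite to the 8a-methyl (labdane locants: 6α,7α-epoxy, 8β-methyl, 9β-formyl)
Conditions: dimethyldioxirane (1.2 equiv), acetone/CH2Cl2, 0 °C
Reagents that add atoms: dimethyldioxirane, CC1(C)OO1
Why: Dimethyldioxirane epoxidises the only alkene under neutral conditions faster than it oxidises the hindered formyl group; the β face of C6=C7 is blocked by the axial methyl groups on C4, C8 and C10, so the oxygen should be delivered to the α face.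

Step 10
Reactants: 15 6α,7α-epoxy aldehyde
Product: 16 4-acetoxy-3-hydroxy-2,5,5,8a-tetramethyldecahydronaphthalene-1-carbaldehyde (labdane locants: 6β-acetoxy, 7α-hydroxy, 8β-methyl, 9β-formyl; trans-fused)
Conditions: AcOH, NaOAc, 60 °C
Reagents that add atoms: acetic acid, CC(=O)O
Why: Acid-assisted epoxide opening follows the rule of trans-diaxial opening: attack at C6 from the β face, anti to the C6–O bond, leads directly to the chair with 6β-acetoxy and 7α-hydroxy, whereas attack at C7 would pass the pseudoaxial 8β-methyl and go through a twist-boat. C6 is inverted, C7 keeps the epoxide oxygen, and the NaOAc buffer should hold back cationic rearrangement.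

Step 11
Reactants: 16 6β-acetoxy-7α-hydroxy aldehyde
Product: 17 the 7α-triethylsilyl ether of 16 with the formyl group as its triethylsilyl enol ether (C9=C11H–OSiEt3, E/Z mixture; 8β-methyl retained)
Conditions: Et3SiOTf (3 equiv), Et3N (5 equiv), CH2Cl2, 0 °C → rt; non-aqueous work-up
Reagents that add atoms: triethylsilyl trifluoromethanesulfonate, CC[Si](CC)(CC)OS(=O)(=O)C(F)(F)F
Why: Et3SiOTf with Et3N silylates the secondary alcohol and, by O-silylation and loss of the single α-hydrogen at C9, converts the aldehyde into its silyl enol ether in the same operation; the hindered acetate is not affected.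

Step 12
Reactants: 17 bis-silyl compound
Product: 18 4-acetoxy-2,5,5,8a-tetramethyl-3-(triethylsilyloxy)-3,4,4a,5,6,7,8,8a-octahydronaphthalene-1-carbaldehyde (labdane locants: 6β-acetoxy, 7α-silyloxy, C8=C9, C11 formyl)
Conditions: Pd(OAc)2 (1.1 equiv), MeCN, rt
Reagents that add atoms: none
Why: Saegusa–Ito oxidation: divalent palladium forms the C9-bound enolate with loss of the silyl group, and syn β-hydride elimination of H8 (the only β-hydrogen, since C10 is quaternary) gives the C8=C9 enal and zerovalent palladium; the C8 and C9 stereocentres are removed as planned.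

Step 13
Reactants: 18 6β-acetoxy-7α-silyloxy enal
Product: 19 1-ethenyl-2,5,5,8a-tetramethyl-3-(triethylsilyloxy)-3,4,4a,5,6,7,8,8a-octahydronaphthalen-4-yl acetate (labdane locants: 6β-acetoxy, 7α-silyloxy, C8=C9–C11=C12)
Conditions: Ph3PCH3Br, KN(SiMe3)2, THF, 0 °C; then 18, 0 °C → rt
Reagents that add atoms: methyltriphenylphosphonium bromide (as its ylide), C[P+](c1ccccc1)(c1ccccc1)c1ccccc1.[Br-]
Why: Wittig methylenation: the non-stabilised ylide should react with the conjugated, flanked formyl group (as it does with cyclocitral-type aldehydes) much faster than with the hindered axial acetate.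

Step 14
Reactants: 20 but-2-yn-1-ol
Product: 22 (Z)-3-iodobut-2-en-1-ol, via cyclic vinylalanate 21 (not isolated)
Conditions: NaAlH2(OCH2CH2OMe)2, Et2O, 0 °C → rt; then I2, THF, −78 °C → 0 °C
Reagents that add atoms: iodine, II
Why: Hydroxyl-directed trans-hydroalumination of the propargylic alcohol places aluminium on C13 in a five-membered alanate, and iodinolysis with retention gives the iodoalkene with iodine cis to the hydroxymethyl group (Z).

Step 15
Reactants: 22 (Z)-3-iodobut-2-en-1-ol
Product: 23 tert-butyl{[(2Z)-3-iodobut-2-en-1-yl]oxy}dimethylsilane
Conditions: t-BuMe2SiCl, imidazole, DMF, rt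
Reagents that add atoms: tert-butyldimethylsilyl chloride, CC(C)(C)[Si](C)(C)Cl
Why: Standard silylation of a primary alcohol; the ether keeps the alkoxide out of the cross-coupling and is removed at the end together with the C7 silyl ether.

Step 16
Reactants: 19 diene acetate; 23 tert-butyl{[(2Z)-3-iodobut-2-en-1-yl]oxy}dimethylsilane
Product: 25 the 7-O-triethylsilyl, 15-O-tert-butyldimethylsilyl ether of the target, via B-alkyl-9-BBN borane 24 (not isolated)
Conditions: 9-BBN-H (2 equiv), THF, 0 °C → rt; then 23, Pd(dppf)Cl2 (10 mol %), AsPh3, Cs2CO3, DMF/H2O, rt
Reagents that add atoms: none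
Why: The dialkylborane adds anti-Markovnikov to the monosubstituted C11=C12 alkene only (the tetrasubstituted C8=C9 alkene and the ester are inert), and the B-alkyl Suzuki–Miyaura coupling forms C12–C13 with retention of the Z geometry under mild aqueous carbonate that the hindered acetate should tolerate.

Step 17
Reactants: 25 bis-silyl ether
Product: 26 (1S,2S,4aS,8aS)-2-hydroxy-4-[(3Z)-5-hydroxy-3-methylpent-3-en-1-yl]-3,4a,8,8-tetramethyl-1,2,4a,5,6,7,8,8a-octahydronaphthalen-1-yl acetate (the target)
Conditions: HF·pyridine, pyridine, THF, 0 °C → rt
Reagents that add atoms: none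
Why: Pyridine-buffered fluoride cleaves both silyl ethers without acid strong enough to ionise the allylic C7 alcohol or base strong enough to cleave the acetate; acyl migration is not possible between trans-diaxial oxygens.

## Compound list

1 | isobutyronitrile | CC(C)C#N | starting material
2 | (5-chloropent-1-yn-1-yl)trimethylsilane | C[Si](C)(C)C#CCCCCl | starting material
3 | lithiated isobutyronitrile | [Li+].C[C-](C)C#N | intermediate
4 | 2,2-dimethyl-7-(trimethylsilyl)hept-6-ynenitrile | N#CC(C)(C)CCCC#C[Si](C)(C)C | intermediate
5 | N-(diisobutylaluminio) aldimine of 6 | CC(C)C[Al](CC(C)C)N=CC(C)(C)CCCC#C[Si](C)(C)C | intermediate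
6 | 2,2-dimethyl-7-(trimethylsilyl)hept-6-ynal | O=CC(C)(C)CCCC#C[Si](C)(C)C | intermediate
7 | [(7E)-8-iodo-6,6-dimethyloct-7-en-1-yn-1-yl]trimethylsilane | I/C=C/C(C)(C)CCCC#C[Si](C)(C)C | intermediate
8 | (E)-prop-1-en-1-ylboronic acid | C/C=C/B(O)O | starting material
9 | trimethyl[(7E,9E)-6,6-dimethylundeca-7,9-dien-1-yn-1-yl]silane | C/C=C/C=C/C(C)(C)CCCC#C[Si](C)(C)C | intermediate
10 | (7E,9E)-6,6-dimethylundeca-7,9-dien-1-yne | C/C=C/C=C/C(C)(C)CCCC#C | intermediate
11 | dimethyl[(1E,7E,9E)-2,6,6-trimethylundeca-1,7,9-trien-1-yl]alane | C[Al](C)/C=C(\C)CCCC(C)(C)/C=C/C=C/C | intermediate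
12 | (2E,8E,10E)-3,7,7-trimethyldodeca-2,8,10-trien-1-ol | OC/C=C(\C)CCCC(C)(C)/C=C/C=C/C | intermediate
13 | (2E,8E,10E)-3,7,7-trimethyldodeca-2,8,10-trienal | O=C/C=C(\C)CCCC(C)(C)/C=C/C=C/C | intermediate
14 | (1S,2S,4aS,8aS)-2,5,5,8a-tetramethyl-1,2,4a,5,6,7,8,8a-octahydronaphthalene-1-carbaldehyde | C1=C[C@H](C)[C@H](C=O)[C@@]2(C)CCCC(C)(C)[C@H]12 | intermediate
15 | 6α,7α-epoxide of 14 (8β-methyl, 9β-formyl) | O1[C@H]2[C@@H]1[C@H](C)[C@H](C=O)[C@@]3(C)CCCC(C)(C)[C@H]23 | intermediate
16 | 6β-acetoxy-7α-hydroxy aldehyde (8β-methyl, 9β-formyl) | CC(=O)O[C@@H]1[C@@H](O)[C@H](C)[C@H](C=O)[C@@]2(C)CCCC(C)(C)[C@H]12 | intermediate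
17 | 6β-acetoxy-7α-(triethylsilyloxy) triethylsilyl enol ether (C9=C11) | CC(=O)O[C@@H]1[C@@H](O[Si](CC)(CC)CC)[C@H](C)C(=CO[Si](CC)(CC)CC)[C@@]2(C)CCCC(C)(C)[C@H]12 | intermediate
18 | 6β-acetoxy-7α-(triethylsilyloxy)-8-en-11-al | CC(=O)O[C@@H]1[C@@H](O[Si](CC)(CC)CC)C(C)=C(C=O)[C@@]2(C)CCCC(C)(C)[C@H]12 | intermediate
19 | 6β-acetoxy-7α-(triethylsilyloxy)-8,11-diene | CC(=O)O[C@@H]1[C@@H](O[Si](CC)(CC)CC)C(C)=C(C=C)[C@@]2(C)CCCC(C)(C)[C@H]12 | intermediate
20 | but-2-yn-1-ol | CC#CCO | starting material
21 | sodium cyclic vinylalanate from 20 | CC1=CCO[Al-]1(OCCOC)OCCOC.[Na+] | intermediate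
22 | (Z)-3-iodobut-2-en-1-ol | C/C(I)=C/CO | intermediate
23 | tert-butyl{[(2Z)-3-iodobut-2-en-1-yl]oxy}dimethylsilane | C/C(I)=C/CO[Si](C)(C)C(C)(C)C | intermediate
24 | B-alkyl-9-borabicyclo[3.3.1]nonane from 19 (boron on C12) | CC(=O)O[C@@H]1[C@@H](O[Si](CC)(CC)CC)C(C)=C(CCB3C4CCCC3CCC4)[C@@]2(C)CCCC(C)(C)[C@H]12 | intermediate
25 | 7-O-triethylsilyl, 15-O-tert-butyldimethylsilyl ether of 26 | CC(=O)O[C@@H]1[C@@H](O[Si](CC)(CC)CC)C(C)=C(CC/C(C)=C\CO[Si](C)(C)C(C)(C)C)[C@@]2(C)CCCC(C)(C)[C@H]12 | intermediate
26 | (1S,2S,4aS,8aS)-2-hydroxy-4-[(3Z)-5-hydroxy-3-methylpent-3-en-1-yl]-3,4a,8,8-tetramethyl-1,2,4a,5,6,7,8,8a-octahydronaphthalen-1-yl acetate | CC(=O)O[C@@H]1[C@@H](O)C(C)=C(CC/C(C)=C\CO)[C@@]2(C)CCCC(C)(C)[C@H]12 | target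

## Step count and least certain steps

Total: 17 steps. Longest linear sequence: 15 steps (steps 1–13, 16, 17). Steps 14 and 15 make fragment 23.

**Step 8 (key step).** A β,β-disubstituted enal forms its iminium ion slowly and the β-carbon is crowded, so turnover may stall. Reversible loss of a γ-hydrogen (dienamine formation) can meanwhile isomerise C9=C10 from E to Z or move it out of conjugation. A Z dienophile would lead to the cis-fused adduct or to the mirror-image ring fusion and lower the enantiomeric purity. Exo cyclisation is the other leak.
Fallback, from 13 back to 14: cyclise 13 with Me2AlCl in CH2Cl2 (−78 °C → 0 °C), a carbonyl-activated, endo-selective intramolecular Diels–Alder reaction with no amine and hence no dienamine, to the racemic trans-fused aldehyde F1. Reduce with NaBH4 to the racemic alcohol F2. Acylate with (1S)-camphanic chloride and separate the diastereomeric esters by crystallisation or chromatography to obtain the camphanate F3 of the wanted enantiomer. Hydrolyse with LiOH to the alcohol F4, and oxidise with TEMPO/PhI(OAc)2 to rejoin the route at 14.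

**Step 10.** Capture at C6 has to take place on the axial β trajectory, next to the axial methyl groups on C4 and C10. With a weak nucleophile this may be slow enough for attack at C7, a hydride shift to a ketone, or participation of the formyl group to take over.
Fallback, from 15 back to 17: hydrolyse 15 with dilute HClO4 in aqueous THF, where water is the smallest nucleophile and is present in large excess, to the trans-diaxial diol F5. Silylate the far less hindered 7α-hydroxyl with Et3SiCl/imidazole to the mono-silyl ether F6. Acetylate the 6β-hydroxyl under forcing conditions (Ac2O, DMAP, Et3N, 40 °C) to the acetate F7. The conditions of step 11 then convert F7 into 17.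

**Step 12.** Palladation at C9, which is flanked by the quaternary C10 and the substituted C8, may be slow, so that protodesilylation back to the aldehyde competes. The β-hydride elimination also needs palladium on the α face, syn to H8.
Fallback, from 17 back to 18: treat 17 with PhSeCl at −78 °C; selenium should enter anti to the methyl groups on C8 and C10 and give the α-phenylselanyl aldehyde F8. Oxidise with H2O2/pyridine; syn elimination of the selenoxide with H8 should give 18.

**Step 6.** The Lewis-acidic methylzirconium and methylaluminium species may react with the conjugated diene (oligomerisation or carbometalation), or the hydroxymethylation of the alkenylalane may be incomplete.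
Fallback, from 10 back to 12: hydrate the alkyne (Ph3PAuNTf2 cat., MeOH/H2O) to the methyl ketone F9. Olefinate by a Horner–Wadsworth–Emmons reaction (triethyl phosphonoacetate, NaH) to the ester F10, removing the minor Z isomer by chromatography. Reduce with i-Bu2AlH to 12.

**Step 16.** Hydroboration of the twisted, hindered diene may be slow. In the basic aqueous medium, protodeboronation or partial loss of the acetate may compete with transmetalation.
Fallback, from 19 back to 25: hydroborate 19 as before and oxidise with NaBO3 to the primary alcohol F11. Convert it with I2/PPh3/imidazole to the iodide F12. Insert zinc (Zn dust, LiCl, THF) to give the alkylzinc iodide F13, and couple with 23 under Pd(PPh3)4 (Negishi coupling, non-aqueous and base-free) to 25.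

## Further compounds

F1 | step 8 | racemic 14 (both enantiomers of the trans-fused endo adduct) | C1=C[C@H](C)[C@H](C=O)[C@@]2(C)CCCC(C)(C)[C@H]12.C1=C[C@@H](C)[C@@H](C=O)[C@]2(C)CCCC(C)(C)[C@@H]12
F2 | step 8 | racemic (2,5,5,8a-tetramethyl-1,2,4a,5,6,7,8,8a-octahydronaphthalen-1-yl)methanol, relative configuration as in 14 | C1=C[C@H](C)[C@H](CO)[C@@]2(C)CCCC(C)(C)[C@H]12.C1=C[C@@H](C)[C@@H](CO)[C@]2(C)CCCC(C)(C)[C@@H]12
F3 | step 8 | [(1S,2S,4aS,8aS)-2,5,5,8a-tetramethyl-1,2,4a,5,6,7,8,8a-octahydronaphthalen-1-yl]methyl (1S)-camphanate | C1=C[C@H](C)[C@H](COC(=O)[C@@]34CC[C@@](C)(C(=O)O3)C4(C)C)[C@@]2(C)CCCC(C)(C)[C@H]12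
F4 | step 8 | [(1S,2S,4aS,8aS)-2,5,5,8a-tetramethyl-1,2,4a,5,6,7,8,8a-octahydronaphthalen-1-yl]methanol | C1=C[C@H](C)[C@H](CO)[C@@]2(C)CCCC(C)(C)[C@H]12
F5 | step 10 | 6β,7α-dihydroxy aldehyde (8β-methyl, 9β-formyl) | O[C@@H]1[C@@H](O)[C@H](C)[C@H](C=O)[C@@]2(C)CCCC(C)(C)[C@H]12
F6 | step 10 | 6β-hydroxy-7α-(triethylsilyloxy) aldehyde | O[C@@H]1[C@@H](O[Si](CC)(CC)CC)[C@H](C)[C@H](C=O)[C@@]2(C)CCCC(C)(C)[C@H]12
F7 | step 10 | 6β-acetoxy-7α-(triethylsilyloxy) aldehyde | CC(=O)O[C@@H]1[C@@H](O[Si](CC)(CC)CC)[C@H](C)[C@H](C=O)[C@@]2(C)CCCC(C)(C)[C@H]12
F8 | step 12 | 6β-acetoxy-9α-(phenylselanyl)-7α-(triethylsilyloxy) aldehyde | CC(=O)O[C@@H]1[C@@H](O[Si](CC)(CC)CC)[C@H](C)[C@@](C=O)([Se]c3ccccc3)[C@@]2(C)CCCC(C)(C)[C@H]12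
F9 | step 6 | (7E,9E)-6,6-dimethylundeca-7,9-dien-2-one | C/C=C/C=C/C(C)(C)CCCC(C)=O
F10 | step 6 | ethyl (2E,8E,10E)-3,7,7-trimethyldodeca-2,8,10-trienoate | CCOC(=O)/C=C(\C)CCCC(C)(C)/C=C/C=C/C
F11 | step 16 | 6β-acetoxy-7α-(triethylsilyloxy)-8-en-12-ol (primary alcohol on C12) | CC(=O)O[C@@H]1[C@@H](O[Si](CC)(CC)CC)C(C)=C(CCO)[C@@]2(C)CCCC(C)(C)[C@H]12
F12 | step 16 | the corresponding C12 iodide | CC(=O)O[C@@H]1[C@@H](O[Si](CC)(CC)CC)C(C)=C(CCI)[C@@]2(C)CCCC(C)(C)[C@H]12
F13 | step 16 | the corresponding C12 alkylzinc iodide | CC(=O)O[C@@H]1[C@@H](O[Si](CC)(CC)CC)C(C)=C(CC[Zn]I)[C@@]2(C)CCCC(C)(C)[C@H]12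
A1 | alternative 1 | cis-fused 2,5,5,8a-tetramethyl-4a,5,8,8a-tetrahydronaphthalene-1,4-dione | O=C1C=C(C)C(=O)[C@@]2(C)CC=CC(C)(C)[C@@H]12
A2 | alternative 1 | 4-methylpenta-1,3-diene | CC(C)=CC=C
A3 | alternative 1 | 2,6-dimethyl-1,4-benzoquinone | O=C1C=C(C)C(=O)C(C)=C1
A4 | alternative 2 | trans-fused 2,5,5,8a-tetramethyloctahydronaphthalene-1,4-dione (5α-H, 8α-methyl, 10β-methyl) | O=C1C[C@@H](C)C(=O)[C@@]2(C)CCCC(C)(C)[C@H]12
A5 | alternative 2 | Se-phenyl (2R)-2-methyl-4-oxo-4-(2,6,6-trimethylcyclohex-1-en-1-yl)butaneselenoate | CC1=C(C(=O)C[C@@H](C)C(=O)[Se]c2ccccc2)C(C)(C)CCC1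
A6 | alternative 3 | 4-(tert-butyldimethylsilyloxy)-2,5,5,8a-tetramethyl-3,5,6,7,8,8a-hexahydronaphthalene-1-carbaldehyde | CC1=C(C=O)[C@@]2(C)CCCC(C)(C)C2=C(O[Si](C)(C)C(C)(C)C)C1
A7 | alternative 3 | but-2-ynal | CC#CC=O
A8 | alternative 3 | tert-butyldimethyl{[1-(2,6,6-trimethylcyclohex-1-en-1-yl)ethenyl]oxy}silane | C=C(O[Si](C)(C)C(C)(C)C)C1=C(C)CCCC1(C)C
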